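**Plan**
- Cuts (ansamycin numbering: C1 lactam carbonyl, C15 benzylic carbon, N on C20): carbamate and silyl groups first, then N–C20 (aryl amidation), C3–C4 (B-alkyl Suzuki), C6–C7 (methoxyallylboration), C8=C9 (Wittig), C15–C16 (aryllithium on a lactone), C10–C11 (aldol).
- Enabling feature: C12–C13–C14(CH3)–C15 has the carbon pattern of a 4-methylfuran (C12 = furan C2, C15 = furan C5), and the C11 carbinol sits on C12. Oxidation therefore makes C12 a ketone and C15 an aldehyde, and O11 closes the six-membered ring O11–C11–C12–C13–C14–C15.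
- Forward order: aldol, furan-to-pyranone ring expansion, decoration of that ring, opening by the arene at C15, chain growth C9 to C7 to C4/C1, closure of the 19-membered lactam, carbamate, desilylation.
- Stereochemistry: C10/C11 from the oxazolidinone; C12 from the ring (axial hydride, alcohol trans to the C11 side chain); C14 from the C12 hydroxyl (directed hydrogenation); C15 from the CBS catalyst; C6/C7 from the Ipc2B reagent. Both E alkenes come from a stabilised ylide and a stereoretentive coupling.

Key step: step 4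

Remark: 2 is taken as a catalogue compound, and hydroxy ketone 18 is drawn in its open form although it may rest partly as the cyclic hemiketal.

**Step 1**
Reactants: 1 (R)-4-benzyl-3-propionyloxazolidin-2-one; 2 4-methylfuran-2-carbaldehyde
Product: 4 (R)-4-benzyl-3-[(2R,3R)-3-hydroxy-2-methyl-3-(4-methylfuran-2-yl)propanoyl]oxazolidin-2-one, via Z-dibutylboron enolate 3 (not isolated)
Conditions: Bu2BOTf, Et3N, CH2Cl2, 0 °C; 2, −78 to 0 °C; pH 7 buffer, MeOH, 30% H2O2, 0 °C
Reagents that add atoms: none
Why: Evans boron syn aldol, in which the Z enolate reacts through a closed chair whose face is fixed by the benzyl group of the (R)-auxiliary, so C10 and C11 should form with the syn relation and absolute sense of the target.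

**Step 2**
Reactants: 4 syn aldol imide
Product: 5 (1R,2S)-2-methyl-1-(4-methylfuran-2-yl)propane-1,3-diol
Conditions: LiBH4, MeOH (1 equiv), THF, 0 °C
Reagents that add atoms: none
Why: Reductive cleavage of an N-acyl oxazolidinone takes the exocyclic carbonyl to the C9 alcohol without touching furan or stereocentres, and the auxiliary is recovered.

**Step 3**
Reactants: 5 diol
Product: 6 (1R,2S)-3-(tert-butyldimethylsilyloxy)-2-methyl-1-(4-methylfuran-2-yl)propan-1-ol
Conditions: TBSCl (1.05 equiv), imidazole, CH2Cl2, 0 °C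
Reagents that add atoms: tert-butyldimethylsilyl chloride, CC(C)(C)[Si](C)(C)Cl
Why: Sterically selective silylation of the primary alcohol leaves the secondary furyl carbinol O11 free for the ring closure.

**Step 4**
Reactants: 6 furyl carbinol
Product: 8 (2R)-2-[(2S)-1-(tert-butyldimethylsilyloxy)propan-2-yl]-6-hydroxy-5-methyl-2H-pyran-3(6H)-one (anomer mixture at C15), via cis-enedione 7 (not isolated)
Conditions: NBS (1.05 equiv), NaHCO3, THF/H2O 4:1, 0 °C
Reagents that add atoms: water, O
Why: NBS attacks the unsubstituted alpha carbon C15 of the electron-rich furan and water adds at the other alpha carbon C12, giving a 2,5-dihydrofuran that loses HBr and opens to the cis-enedione 7 with C12 as ketone and C15 as aldehyde. This is the Achmatowicz oxidative ring expansion of a furfuryl alcohol, the standard entry to 6-hydroxy-2H-pyran-3(6H)-ones. The C11 hydroxyl then adds to the C15 aldehyde in a 6-exo-trig hemiacetalisation that forms the O11–C15 bond and the ring O11–C11–C12–C13–C14–C15, the Z geometry inherited from the furan holding the two ends within reach. The only new stereocentre is the anomeric C15, which settles under thermodynamic (anomeric) control as a mixture and is erased later, while C10 and C11 pass through unchanged. The step needs oxidation of the furan alone beside a free secondary alcohol and a silyl ether, which the much higher nucleophilicity of the furan secures, and it needs C11, now alpha to a ketone, to hold its configuration, which the bicarbonate buffer and 0 °C secure. Because O11 becomes the ring oxygen, O12 is the only oxygen left open for the later methylation.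

**Step 5**
Reactants: 8 pyranone lactol
Product: 9 (2R,6S)-6-(benzyloxy)-2-[(2S)-1-(tert-butyldimethylsilyloxy)propan-2-yl]-5-methyl-2H-pyran-3(6H)-one (2,6-trans)
Conditions: BnOH (3 equiv), CSA (5 mol %), 4 Å MS, CH2Cl2, 0 °C to rt
Reagents that add atoms: benzyl alcohol, OCc1ccccc1
Why: Fischer-type acid-catalysed glycosidation under equilibrating conditions, where the anomeric effect places the benzyloxy group axial and trans to the equatorial C11 side chain, and the small excess of alcohol in an aprotic medium spares the primary silyl ether.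

**Step 6**
Reactants: 9 benzyl acetal enone
Product: 10 (2R,3S,6S)-6-(benzyloxy)-2-[(2S)-1-(tert-butyldimethylsilyloxy)propan-2-yl]-5-methyl-3,6-dihydro-2H-pyran-3-ol
Conditions: NaBH4, CeCl3·7H2O, MeOH/CH2Cl2, −78 °C
Reagents that add atoms: none
Why: Luche 1,2-reduction, in which hydride enters axially on the face away from the axial benzyloxy group, as is usual for 2,6-trans 6-alkoxypyranones, so the C12 alcohol should be equatorial and trans to the C11 side chain (12S).

**Step 7**
Reactants: 10 allylic alcohol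
Product: 11 (2R,3S,5S,6S)-6-(benzyloxy)-2-[(2S)-1-(tert-butyldimethylsilyloxy)propan-2-yl]-5-methyltetrahydro-2H-pyran-3-ol
Conditions: [Ir(cod)(PCy3)(py)]PF6 (5 mol %), H2 (1 atm), CH2Cl2, rt
Reagents that add atoms: none
Why: Hydroxyl-directed homogeneous hydrogenation of a cyclic allylic alcohol, where the cationic iridium binds O12 and delivers both hydrogens to C13=C14 on the hydroxyl face, which puts the C14 methyl trans to O12 (14S) and leaves the benzyl acetal intact.

**Step 8**
Reactants: 11 saturated alcohol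
Product: 12 C12 methyl ether of 11 (10S,11R,12S,14S,15S)
Conditions: NaH, MeI, THF, 0 °C to rt
Reagents that add atoms: iodomethane, CI
Why: Williamson etherification of the only free hydroxyl, done while C15 is still an acetal so that the axial C14 methyl has no acidic neighbour and cannot epimerise.

**Step 9**
Reactants: 12 benzyl acetal methyl ether
Product: 13 6-[(2S)-1-(tert-butyldimethylsilyloxy)propan-2-yl]-5-methoxy-3-methyltetrahydro-2H-pyran-2-ol (11R,12S,14S; anomer mixture)
Conditions: H2 (1 atm), 10% Pd/C, EtOAc, rt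
Reagents that add atoms: none
Why: Neutral hydrogenolysis of the anomeric benzyl group frees the lactol without acid, so the silyl ether survives.

**Step 10**
Reactants: 13 lactol
Product: 14 (3S,5S,6R)-6-[(2S)-1-(tert-butyldimethylsilyloxy)propan-2-yl]-5-methoxy-3-methyltetrahydro-2H-pyran-2-one
Conditions: TEMPO (10 mol %), PhI(OAc)2, CH2Cl2, rt
Reagents that add atoms: none
Why: Oxoammonium (TEMPO) oxidation of a lactol to the lactone runs without base, so the axial methyl at C14, now alpha to a carbonyl, should keep its configuration.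

**Step 11**
Reactants: 15 3,5-dibromophenol
Product: 16 (3,5-dibromophenoxy)triisopropylsilane
Conditions: TIPSCl, imidazole, DMF, rt
Reagents that add atoms: triisopropylsilyl chloride, CC(C)[Si](Cl)(C(C)C)C(C)C
Why: Standard phenol silylation, with the triisopropylsilyl group chosen because it is the aryl silyl ether most resistant to the bases used later and still falls with fluoride at the end.

**Step 12**
Reactants: 14 lactone; 16 dibromoarene
Product: 18 (2S,4S,5R,6S)-1-[3-bromo-5-(triisopropylsilyloxy)phenyl]-7-(tert-butyldimethylsilyloxy)-5-hydroxy-4-methoxy-2,6-dimethylheptan-1-one, via aryllithium 17 (not isolated)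
Conditions: 16, n-BuLi (1.0 equiv), Et2O, −78 °C; 14, −78 °C; AcOH/THF quench at −78 °C
Reagents that add atoms: none
Why: Single bromine–lithium exchange followed by acyl substitution on the lactone forms C15–C16, since the lithium hemiketal is stable at −78 °C and blocks a second addition, and the cold acidic quench protects C14.

**Step 13**
Reactants: 18 hydroxy ketone
Product: 19 C11 tert-butyldimethylsilyl ether of 18
Conditions: TBSOTf, 2,6-lutidine, CH2Cl2, −78 to 0 °C
Reagents that add atoms: tert-butyldimethylsilyl triflate, CC(C)(C)[Si](C)(C)OS(=O)(=O)C(F)(F)F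
Why: Silyl triflate silylation of the secondary alcohol is faster than that of the tertiary hemiketal hydroxyl, so the ring–chain equilibrium drains into the open-chain ketone.

**Step 14**
Reactants: 19 aryl ketone
Product: 20 (15R)-benzylic alcohol (10S,11R,12S,14S,15R)
Conditions: 2-methyl-CBS-oxazaborolidine (0.5 equiv; the enantiomer that gives the (15R) alcohol), BH3·SMe2, toluene, −30 °C; MeOH
Reagents that add atoms: none
Why: Corey–Bakshi–Shibata reduction of an aryl alkyl ketone, in which the appropriate enantiomer of the catalyst places the aryl group in the large-group position and delivers hydride to the face that gives the R carbinol, so C15 is set by the reagent.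

**Step 15**
Reactants: 20 benzylic alcohol
Product: 21 C9,C11,C15-tris(tert-butyldimethylsilyl) ether
Conditions: TBSOTf, 2,6-lutidine, CH2Cl2, 0 °C
Reagents that add atoms: tert-butyldimethylsilyl triflate, CC(C)(C)[Si](C)(C)OS(=O)(=O)C(F)(F)F
Why: Routine silyl triflate protection masks O15 so that only O7 will be free when the carbamate is installed.

**Step 16**
Reactants: 21 tris(silyl) ether
Product: 22 C9 primary alcohol
Conditions: HF·pyridine, pyridine, THF, 0 °C
Reagents that add atoms: none
Why: Buffered HF·pyridine removes a primary tert-butyldimethylsilyl ether much faster than hindered secondary ones or an aryl triisopropylsilyl ether (rate-based selective desilylation).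

**Step 17**
Reactants: 22 primary alcohol
Product: 23 C9 aldehyde (10R by the changed priorities, same spatial arrangement)
Conditions: Dess–Martin periodinane, CH2Cl2, 0 °C to rt
Reagents that add atoms: none
Why: Dess–Martin oxidation is mild and base-free, so the alpha stereocentre C10 and the beta-silyloxy group should be retained.

**Step 18**
Reactants: 23 aldehyde; 24 2-(triphenylphosphoranylidene)propanal
Product: 25 (8E)-enal with C7 as the aldehyde carbon
Conditions: toluene, 90 °C
Reagents that add atoms: none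
Why: Wittig olefination with a stabilised ylide forms C8=C9 under thermodynamic control of the oxaphosphetane and therefore as the E trisubstituted enal, which is too unreactive to add a second ylide.

**Step 19**
Reactants: 25 enal; 26 allyl methyl ether
Product: 28 (6S,7S)-6-methoxy-7-hydroxy compound bearing the C4=C5 vinyl group, via Z-methoxyallylborane 27 (not isolated)
Conditions: 26, s-BuLi, THF, −78 °C; (+)-Ipc2BOMe [from (−)-α-pinene]; BF3·OEt2; 25, −78 °C; HOCH2CH2NH2, rt
Reagents that add atoms: none
Why: Brown alkoxyallylboration, where the Z gamma-methoxyallylborane reacts through a chair transition state to give the syn methoxy alcohol, the isopinocampheyl groups choose the aldehyde face, and the non-basic ethanolamine work-up spares the aryl silyl ether.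

**Step 20**
Reactants: 29 diethyl methylmalonate; 30 iodoform
Product: 31 diethyl 2-(diiodomethyl)-2-methylmalonate
Conditions: NaH, Et2O, reflux; CHI3
Reagents that add atoms: none
Why: Alkylation of the malonate enolate with iodoform is the established first stage of the route to beta-iodomethacrylic acid and brings in C3.

**Step 21**
Reactants: 31 diiodomethyl malonate
Product: 32 (E)-3-iodo-2-methylprop-2-enoic acid
Conditions: KOH, EtOH/H2O, reflux; HCl
Reagents that add atoms: potassium hydroxide, [K+].[OH-]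
Why: Saponification followed by decarboxylative anti elimination of iodide gives the E iodoacrylic acid as the more stable and known isomer.

**Step 22**
Reactants: 32 iodoacrylic acid
Product: 34 (E)-3-iodo-2-methylprop-2-enamide, via acid chloride 33 (not isolated)
Conditions: (COCl)2, DMF (cat.), CH2Cl2, 0 °C to rt; NH3 in dioxane, 0 °C
Reagents that add atoms: ammonia, N
Why: Acid chloride formation and aminolysis give the primary amide without touching the vinyl iodide geometry.

**Step 23**
Reactants: 28 vinyl compound; 34 iodoacrylamide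
Product: 36 seco primary amide (2E,6S,7S,8E,10S,11R,12S,14S,15R), via B-alkyl-9-BBN adduct 35 (not isolated)
Conditions: 9-BBN (3 equiv), THF, rt; 3 M aq K3PO4, 34, Pd(dppf)Cl2·CH2Cl2 (5 mol %), AsPh3, DMF, rt
Reagents that add atoms: none
Why: 9-BBN hydroborates only the monosubstituted alkene (the C7 hydroxyl is borylated in passing and freed by the aqueous base), and the B-alkyl Suzuki–Miyaura coupling forms C3–C4 with retention because the activated vinyl iodide undergoes oxidative addition at rt far faster than the aryl bromide.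

**Step 24**
Reactants: 36 seco amide
Product: 37 19-membered macrolactam with free C7 hydroxyl
Conditions: CuI (30 mol %), N,N'-dimethylethylenediamine (60 mol %), K2CO3, toluene (3 mM), 110 °C
Reagents that add atoms: none
Why: Intramolecular Goldberg amidation of the aryl bromide by the primary amide under high dilution, a closure with precedent for 19-membered ansa lactams, in which K2CO3 with the diamine ligand forms only the copper amidate so the much less acidic secondary alcohol stays a spectator.

**Step 25**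
Reactants: 37 macrolactam
Product: 39 C7 carbamate, via N-trichloroacetyl carbamate 38 (not isolated)
Conditions: Cl3CC(O)NCO, CH2Cl2, 0 °C; neutral Al2O3, rt
Reagents that add atoms: trichloroacetyl isocyanate, O=C=NC(=O)C(Cl)(Cl)Cl
Why: Addition of the only free hydroxyl to the activated isocyanate and mild hydrolysis of the trichloroacetyl group on alumina is the standard way to a primary carbamate, and the anilide nitrogen is too poor a nucleophile to compete.

**Step 26**
Reactants: 39 protected carbamate
Product: 40 target CNP0309815.1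
Conditions: HF·pyridine, pyridine, THF, 0 °C to rt
Reagents that add atoms: none
Why: Global fluoride desilylation removes both secondary silyl ethers and the aryl silyl ether in one operation under conditions that allylic carbamates, the benzylic alcohol and the enamide tolerate.

**Compound list**
1 | (R)-4-benzyl-3-propionyloxazolidin-2-one | CCC(=O)N1[C@H](Cc2ccccc2)COC1=O | starting material
2 | 4-methylfuran-2-carbaldehyde | O=Cc1cc(C)co1 | starting material
3 | Z-dibutylboron enolate of 1 | C/C=C(\OB(CCCC)CCCC)N1[C@H](Cc2ccccc2)COC1=O | intermediate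
4 | (R)-4-benzyl-3-[(2R,3R)-3-hydroxy-2-methyl-3-(4-methylfuran-2-yl)propanoyl]oxazolidin-2-one | O=C(N1[C@H](Cc2ccccc2)COC1=O)[C@H](C)[C@@H](O)c1cc(C)co1 | intermediate
5 | (1R,2S)-2-methyl-1-(4-methylfuran-2-yl)propane-1,3-diol | OC[C@H](C)[C@@H](O)c1cc(C)co1 | intermediate
6 | (1R,2S)-3-(tert-butyldimethylsilyloxy)-2-methyl-1-(4-methylfuran-2-yl)propan-1-ol | CC(C)(C)[Si](C)(C)OC[C@H](C)[C@@H](O)c1cc(C)co1 | intermediate
7 | (2Z,5R,6S)-7-(tert-butyldimethylsilyloxy)-5-hydroxy-2,6-dimethyl-4-oxohept-2-enal | CC(C)(C)[Si](C)(C)OC[C@H](C)[C@@H](O)C(=O)/C=C(/C)C=O | intermediate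
8 | (2R)-2-[(2S)-1-(tert-butyldimethylsilyloxy)propan-2-yl]-6-hydroxy-5-methyl-2H-pyran-3(6H)-one | CC(C)(C)[Si](C)(C)OC[C@H](C)[C@H]1OC(O)C(C)=CC1=O | intermediate
9 | (2R,6S)-6-(benzyloxy)-2-[(2S)-1-(tert-butyldimethylsilyloxy)propan-2-yl]-5-methyl-2H-pyran-3(6H)-one | CC(C)(C)[Si](C)(C)OC[C@H](C)[C@H]1O[C@H](OCc2ccccc2)C(C)=CC1=O | intermediate
10 | (2R,3S,6S)-6-(benzyloxy)-2-[(2S)-1-(tert-butyldimethylsilyloxy)propan-2-yl]-5-methyl-3,6-dihydro-2H-pyran-3-ol | CC(C)(C)[Si](C)(C)OC[C@H](C)[C@H]1O[C@H](OCc2ccccc2)C(C)=C[C@@H]1O | intermediate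
11 | (2R,3S,5S,6S)-6-(benzyloxy)-2-[(2S)-1-(tert-butyldimethylsilyloxy)propan-2-yl]-5-methyltetrahydro-2H-pyran-3-ol | CC(C)(C)[Si](C)(C)OC[C@H](C)[C@H]1O[C@H](OCc2ccccc2)[C@@H](C)C[C@@H]1O | intermediate
12 | C12 methyl ether of 11 | CC(C)(C)[Si](C)(C)OC[C@H](C)[C@H]1O[C@H](OCc2ccccc2)[C@@H](C)C[C@@H]1OC | intermediate
13 | C15 lactol (anomer mixture) | CC(C)(C)[Si](C)(C)OC[C@H](C)[C@H]1OC(O)[C@@H](C)C[C@@H]1OC | intermediate
14 | (3S,5S,6R)-6-[(2S)-1-(tert-butyldimethylsilyloxy)propan-2-yl]-5-methoxy-3-methyltetrahydro-2H-pyran-2-one | CC(C)(C)[Si](C)(C)OC[C@H](C)[C@H]1OC(=O)[C@@H](C)C[C@@H]1OC | intermediate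
15 | 3,5-dibromophenol | Oc1cc(Br)cc(Br)c1 | starting material
16 | (3,5-dibromophenoxy)triisopropylsilane | CC(C)[Si](Oc1cc(Br)cc(Br)c1)(C(C)C)C(C)C | intermediate
17 | 3-bromo-5-(triisopropylsilyloxy)phenyllithium | [Li]c1cc(Br)cc(O[Si](C(C)C)(C(C)C)C(C)C)c1 | intermediate
18 | C11-hydroxy C15 aryl ketone (10S,11R,12S,14S) | CC(C)(C)[Si](C)(C)OC[C@H](C)[C@@H](O)[C@@H](OC)C[C@H](C)C(=O)c1cc(Br)cc(O[Si](C(C)C)(C(C)C)C(C)C)c1 | intermediate
19 | C11 silyl ether of 18 | CC(C)(C)[Si](C)(C)OC[C@H](C)[C@@H](O[Si](C)(C)C(C)(C)C)[C@@H](OC)C[C@H](C)C(=O)c1cc(Br)cc(O[Si](C(C)C)(C(C)C)C(C)C)c1 | intermediate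
20 | (15R)-benzylic alcohol | CC(C)(C)[Si](C)(C)OC[C@H](C)[C@@H](O[Si](C)(C)C(C)(C)C)[C@@H](OC)C[C@H](C)[C@@H](O)c1cc(Br)cc(O[Si](C(C)C)(C(C)C)C(C)C)c1 | intermediate
21 | C9,C11,C15-tris(tert-butyldimethylsilyl) ether | CC(C)(C)[Si](C)(C)OC[C@H](C)[C@@H](O[Si](C)(C)C(C)(C)C)[C@@H](OC)C[C@H](C)[C@@H](O[Si](C)(C)C(C)(C)C)c1cc(Br)cc(O[Si](C(C)C)(C(C)C)C(C)C)c1 | intermediate
22 | C9 primary alcohol | OC[C@H](C)[C@@H](O[Si](C)(C)C(C)(C)C)[C@@H](OC)C[C@H](C)[C@@H](O[Si](C)(C)C(C)(C)C)c1cc(Br)cc(O[Si](C(C)C)(C(C)C)C(C)C)c1 | intermediate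
23 | C9 aldehyde | O=C[C@H](C)[C@@H](O[Si](C)(C)C(C)(C)C)[C@@H](OC)C[C@H](C)[C@@H](O[Si](C)(C)C(C)(C)C)c1cc(Br)cc(O[Si](C(C)C)(C(C)C)C(C)C)c1 | intermediate
24 | 2-(triphenylphosphoranylidene)propanal | CC(C=O)=P(c1ccccc1)(c1ccccc1)c1ccccc1 | starting material
25 | (8E)-C7 enal | O=C/C(C)=C/[C@H](C)[C@@H](O[Si](C)(C)C(C)(C)C)[C@@H](OC)C[C@H](C)[C@@H](O[Si](C)(C)C(C)(C)C)c1cc(Br)cc(O[Si](C(C)C)(C(C)C)C(C)C)c1 | intermediate
26 | allyl methyl ether | C=CCOC | starting material
27 | [(Z)-3-methoxyallyl]diisopinocampheylborane from (−)-α-pinene | CO/C=C\CB([C@H]1C[C@H]2C[C@@H]([C@@H]1C)C2(C)C)[C@H]1C[C@H]2C[C@@H]([C@@H]1C)C2(C)C | intermediate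
28 | (6S,7S)-methoxy alcohol with C4=C5 vinyl group | C=C[C@H](OC)[C@@H](O)/C(C)=C/[C@H](C)[C@@H](O[Si](C)(C)C(C)(C)C)[C@@H](OC)C[C@H](C)[C@@H](O[Si](C)(C)C(C)(C)C)c1cc(Br)cc(O[Si](C(C)C)(C(C)C)C(C)C)c1 | intermediate
29 | diethyl methylmalonate | CCOC(=O)C(C)C(=O)OCC | starting material
30 | iodoform | IC(I)I | starting material
31 | diethyl 2-(diiodomethyl)-2-methylmalonate | CCOC(=O)C(C)(C(I)I)C(=O)OCC | intermediate
32 | (E)-3-iodo-2-methylprop-2-enoic acid | OC(=O)/C(C)=C/I | intermediate
33 | (E)-3-iodo-2-methylprop-2-enoyl chloride | ClC(=O)/C(C)=C/I | intermediate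
34 | (E)-3-iodo-2-methylprop-2-enamide | NC(=O)/C(C)=C/I | intermediate
35 | C4 B-alkyl-9-BBN adduct, O7 as 9-BBN borinate | C1CC2CCCC(C1)B2CC[C@H](OC)[C@@H](OB1C2CCCC1CCC2)/C(C)=C/[C@H](C)[C@@H](O[Si](C)(C)C(C)(C)C)[C@@H](OC)C[C@H](C)[C@@H](O[Si](C)(C)C(C)(C)C)c1cc(Br)cc(O[Si](C(C)C)(C(C)C)C(C)C)c1 | intermediate
36 | seco primary amide | NC(=O)/C(C)=C/CC[C@H](OC)[C@@H](O)/C(C)=C/[C@H](C)[C@@H](O[Si](C)(C)C(C)(C)C)[C@@H](OC)C[C@H](C)[C@@H](O[Si](C)(C)C(C)(C)C)c1cc(Br)cc(O[Si](C(C)C)(C(C)C)C(C)C)c1 | intermediate
37 | macrolactam, C7 hydroxyl free | CO[C@H]1C[C@H](C)[C@@H](O[Si](C)(C)C(C)(C)C)c2cc(O[Si](C(C)C)(C(C)C)C(C)C)cc(c2)NC(=O)/C(C)=C/CC[C@H](OC)[C@@H](O)/C(C)=C/[C@H](C)[C@H]1O[Si](C)(C)C(C)(C)C | intermediate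
38 | C7 N-trichloroacetyl carbamate | CO[C@H]1C[C@H](C)[C@@H](O[Si](C)(C)C(C)(C)C)c2cc(O[Si](C(C)C)(C(C)C)C(C)C)cc(c2)NC(=O)/C(C)=C/CC[C@H](OC)[C@@H](OC(=O)NC(=O)C(Cl)(Cl)Cl)/C(C)=C/[C@H](C)[C@H]1O[Si](C)(C)C(C)(C)C | intermediate
39 | C7 carbamate, O11, O15 and phenol silylated | CO[C@H]1C[C@H](C)[C@@H](O[Si](C)(C)C(C)(C)C)c2cc(O[Si](C(C)C)(C(C)C)C(C)C)cc(c2)NC(=O)/C(C)=C/CC[C@H](OC)[C@@H](OC(N)=O)/C(C)=C/[C@H](C)[C@H]1O[Si](C)(C)C(C)(C)C | intermediate
40 | CNP0309815.1 (2E,6S,7S,8E,10S,11R,12S,14S,15R) | CO[C@H]1C[C@H](C)[C@@H](O)c2cc(O)cc(c2)NC(=O)/C(C)=C/CC[C@H](OC)[C@@H](OC(N)=O)/C(C)=C/[C@H](C)[C@H]1O | target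

**Step count**
Total steps: 26. Longest linear sequence: 22 (steps 1–10, 12–19, 23–26).

**Steps most likely to fail**

1. **Step 7.** The directed delivery has to win on the ring face that also carries the axial benzyloxy group next to C14.
   - What may go wrong: crowding there may slow coordination of iridium. Undirected addition from the open face (poor facial selectivity) or isomerisation of the allylic alcohol to the ketone could then take over.
   - Fallback: the wrong face is closed by a covalent bridge instead of relying on coordination alone. It sets out from 10.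
     - TBAF in THF frees the C9 hydroxyl and gives the diol F1.
     - Catalytic CSA in CH2Cl2 exchanges the benzyloxy group for O9 and gives the bridged unsaturated acetal F2. Its three-atom bridge C10–C9–O9 lies under the face opposite to the C12 hydroxyl.
     - Hydrogenation (H2 over Rh/Al2O3, or the same iridium complex) can then reach only the hydroxyl face and gives the saturated bridged alcohol F3.
     - NaH and MeI give the bridged methyl ether F4.
     - 1 M HCl in THF opens the bridge to the hydroxy lactol F5.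
     - TBSCl with imidazole on the primary alcohol comes back to the route at 13.

2. **Step 14.** The catalyst has to override the Felkin–Anh preference of the alpha-methyl ketone, which points to the other face.
   - What may go wrong: the branched alkyl side narrows the size difference that the oxazaborolidine reads, so facial selectivity may erode. Uncatalysed borane reduction may also gain ground.
   - Fallback: C15 is set by adding the arene to an aldehyde, where the Felkin–Anh preference leads to the 14,15-syn relation of the target. It sets out from lactol 13.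
     - Lactol 13 is treated with aryllithium 17 (2.5 equiv, Et2O, −78 °C). The first equivalent opens the lactol, the second adds to the C15 aldehyde, and the product is the C11,C15-diol F6.
     - TBSOTf (2.5 equiv) with 2,6-lutidine silylates both hydroxyls and comes back to the route at 21.

3. **Step 24.** Ring closure competes with other copper-mediated processes.
   - What may go wrong: intermolecular coupling, protodebromination and arylation of the diamine ligand can all compete. Binding of copper by the free C7 hydroxyl may slow the catalyst further.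
   - Fallback: the ring is closed at C3–C4 instead of N–C20. It sets out from 28.
     - Amination of the aryl bromide with benzophenone imine (Pd2(dba)3, BINAP, Cs2CO3, toluene, 90 °C) gives the N-aryl imine F7.
     - NH2OH·HCl and NaOAc in MeOH free the aniline F8.
     - Acid chloride 33 with pyridine acylates nitrogen selectively and gives the iodoacrylanilide F9.
     - 9-BBN hydroborates the vinyl group to the alkylborane F10.
     - Slow addition of F10 to Pd(dppf)Cl2·CH2Cl2, AsPh3 and Cs2CO3 in DMF/THF/H2O closes the ring by an intramolecular B-alkyl Suzuki–Miyaura coupling. This comes back to the route at 37.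

**Further compounds**
F1 | step 7 | (2R,3S,6S)-6-(benzyloxy)-2-[(2S)-1-hydroxypropan-2-yl]-5-methyl-3,6-dihydro-2H-pyran-3-ol | OC[C@H](C)[C@H]1O[C@H](OCc2ccccc2)C(C)=C[C@@H]1O
F2 | step 7 | 4,8-dimethyl-2,9-dioxabicyclo[3.3.1]non-7-en-6-ol (O9 bound to C15 on the face of the C11 side chain) | C[C@H]1CO[C@@H]2O[C@H]1[C@@H](O)C=C2C
F3 | step 7 | 4,8-dimethyl-2,9-dioxabicyclo[3.3.1]nonan-6-ol (14S) | C[C@H]1CO[C@@H]2O[C@H]1[C@@H](O)C[C@@H]2C
F4 | step 7 | 6-methoxy-4,8-dimethyl-2,9-dioxabicyclo[3.3.1]nonane | C[C@H]1CO[C@@H]2O[C@H]1[C@@H](OC)C[C@@H]2C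
F5 | step 7 | 6-[(2S)-1-hydroxypropan-2-yl]-5-methoxy-3-methyltetrahydro-2H-pyran-2-ol | OC[C@H](C)[C@H]1OC(O)[C@@H](C)C[C@@H]1OC
F6 | step 14 | C11,C15-diol (10S,11R,12S,14S,15R) | CC(C)(C)[Si](C)(C)OC[C@H](C)[C@@H](O)[C@@H](OC)C[C@H](C)[C@@H](O)c1cc(Br)cc(O[Si](C(C)C)(C(C)C)C(C)C)c1
F7 | step 24 | N-aryl benzophenone imine of the C4–C21 fragment | C=C[C@H](OC)[C@@H](O)/C(C)=C/[C@H](C)[C@@H](O[Si](C)(C)C(C)(C)C)[C@@H](OC)C[C@H](C)[C@@H](O[Si](C)(C)C(C)(C)C)c1cc(N=C(c2ccccc2)c2ccccc2)cc(O[Si](C(C)C)(C(C)C)C(C)C)c1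
F8 | step 24 | C20 aniline | C=C[C@H](OC)[C@@H](O)/C(C)=C/[C@H](C)[C@@H](O[Si](C)(C)C(C)(C)C)[C@@H](OC)C[C@H](C)[C@@H](O[Si](C)(C)C(C)(C)C)c1cc(N)cc(O[Si](C(C)C)(C(C)C)C(C)C)c1
F9 | step 24 | (E)-3-iodo-2-methylacrylanilide | C=C[C@H](OC)[C@@H](O)/C(C)=C/[C@H](C)[C@@H](O[Si](C)(C)C(C)(C)C)[C@@H](OC)C[C@H](C)[C@@H](O[Si](C)(C)C(C)(C)C)c1cc(NC(=O)/C(C)=C/I)cc(O[Si](C(C)C)(C(C)C)C(C)C)c1
F10 | step 24 | C4 B-alkyl-9-BBN adduct of F9, O7 as 9-BBN borinate | C1CC2CCCC(C1)B2CC[C@H](OC)[C@@H](OB1C2CCCC1CCC2)/C(C)=C/[C@H](C)[C@@H](O[Si](C)(C)C(C)(C)C)[C@@H](OC)C[C@H](C)[C@@H](O[Si](C)(C)C(C)(C)C)c1cc(NC(=O)/C(C)=C/I)cc(O[Si](C(C)C)(C(C)C)C(C)C)c1
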